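**Plan**
1. Retrosynthetic cuts, in order: the C6 acetate, the C7 isovalerate and the C15 acid oxidation level; C9–C11 (side chain as a five-carbon alkylcerium reagent added to a C9 ketone); C3–C4 (ring A, radical closure); C1–C10 and C10–C20 (two enolate alkylations of (R)-carvone).
2. Enabling feature: quaternary C4 with its methyls C18 and C19 sits on ring-fusion carbon C5, and ring B (C5–C10, C17 on C8, an oxygen-bearing C9 beside quaternary C10) is the carvone ring, whose isopropenyl group is C4/C18/C19. Hydrogen-atom transfer turns it into the tertiary C4 radical, which closes ring A on C3 of a 2-sulfonylallyl group attached to C10.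
3. Forward order: ring B is bought; C20 and the C1–C3 unit are alkylated onto C10; ring A closes (C3–C4); the sulfone is removed while the enone is masked as a silyl dienol ether; C6 is oxygenated; the side chain adds to C9; reductive loss of the C9 hydroxyl moves the alkene to C8=C9 and leaves a C6 ketone; C7 hydroxylation, C6 reduction, two esterifications and C15 oxidation finish the synthesis.
4. Stereochemistry: C5 from (R)-carvone; C10 by alkylation anti to the isopropenyl group; 7α-O and 6β-O by reagent approach to the α-face, away from the axial C10 and C4 methyls; 13E by syn-carboalumination.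

Key step: step 5

Remark on names: bicyclic compounds carry labdane numbering (ring A C1–C5 and C10, ring B C5–C10, C17 on C8, C18/C19 on C4, C20 on C10, side chain C11–C16); α is the face opposite C20; "hexanorlabdane" is the decalin core without C11–C16.
Remark on chemistry: the configurations at C2 of 10 and 11, at C6 of 13–15, 26 and 27, and at C9 of 26–28 are erased later; the isomer expected to predominate is drawn and the other would serve equally.

**Route**

Step 1
Reactants: 1 allyl phenyl sulfide
Product: 3 3-bromo-2-(phenylthio)prop-1-ene, via 1,3-dibromo-2-(phenylthio)propane 2 (not isolated)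
Conditions: Br2 (1.0 equiv), CH2Cl2, −15 °C; then 1.5 M aq NaOH, rt
Reagents that add atoms: bromine, BrBr
Why: Bromine adds to the alkene, the thiiranium ion equilibrates the 2,3-dibromide to the 1,3-dibromo-2-thio isomer (1,2-sulfur shift), and hydroxide then removes HBr (E2) to give the 2-thio allyl bromide; the sulfide oxidation level is used because bromination–elimination of the corresponding sulfone would place the sulfonyl group on the alkene terminus.

Step 2
Reactants: 3 3-bromo-2-(phenylthio)prop-1-ene
Product: 4 3-bromo-2-(phenylsulfonyl)prop-1-ene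
Conditions: mCPBA (2.2 equiv), CH2Cl2, 0 °C → rt
Reagents that add atoms: 3-chloroperoxybenzoic acid, O=C(OO)c1cccc(Cl)c1
Why: Peracid oxidation of sulfide to sulfone is chemoselective because the alkene becomes electron-poor after the first S-oxidation and is not epoxidized.

Step 3
Reactants: 5 (R)-carvone
Product: 7 (5R,6S)-2,6-dimethyl-5-(prop-1-en-2-yl)cyclohex-2-en-1-one (6-methylcarvone), via lithium enolate of carvone 6 (not isolated)
Conditions: LiN(i-Pr)2, THF, −78 °C; then MeI, −78 → 0 °C
Reagents that add atoms: iodomethane, CI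
Why: Kinetic α'-deprotonation of the enone by the hindered amide and SN2 methylation of the cross-conjugated enolate (enolate alkylation) should give mainly the trans isomer, and this new centre is planarized again in step 4.

Step 4
Reactants: 7 6-methylcarvone; 4 3-bromo-2-(phenylsulfonyl)prop-1-ene
Product: 9 (5S,6S)-2,6-dimethyl-6-[2-(phenylsulfonyl)prop-2-en-1-yl]-5-(prop-1-en-2-yl)cyclohex-2-en-1-one, via lithium enolate of 6-methylcarvone 8 (not isolated)
Conditions: LiN(i-Pr)2, THF, −78 → 0 °C; then 4, −78 → −40 °C
Reagents that add atoms: none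
Why: Enolate alkylation of the fully substituted α'-carbon with a very reactive 2-sulfonylallyl bromide (SN2' addition–elimination at its unhindered CH2 terminus) should occur on the enolate face opposite the neighbouring isopropenyl group, so the sulfonylallyl chain ends up trans and the methyl cis to isopropenyl, which is the C10 configuration of the target.

Step 5
Reactants: 9 6-methyl-6-[2-(phenylsulfonyl)allyl]carvone
Product: 10 2α-(phenylsulfonyl)-11,12,13,14,15,16-hexanorlabd-7-en-9-one (trans-decalin; 5α-H; 10β-CH3)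
Conditions: Fe(acac)3 (0.5 equiv), PhSiH3 (2.5 equiv), EtOH/(CH2OH)2 5:1, degassed, 60 °C
Reagents that add atoms: none
Why: An iron hydride formed from Fe(acac)3 and PhSiH3 transfers a hydrogen atom to the terminal CH2 of the electron-rich isopropenyl group to give the tertiary C4 radical, which adds to the unsubstituted terminus C3 of the vinyl sulfone; the α-sulfonyl radical is then reduced by divalent iron and the carbanion protonated by ethanol. This is an intramolecular iron-hydride hydrogen-atom-transfer reductive olefin coupling (radical Giese addition), a known reaction type for 1,1-disubstituted donor alkenes and vinyl sulfone acceptors, including closures that create quaternary carbons. Ring A closes in the 6-endo-trig mode by forming C3–C4, because the 5-exo carbon C2 is fully substituted and carries the sulfonyl group, so attack there is hindered and polarity-mismatched. No ring-fusion centre is created, since C5 and C10 are already trans-disposed in 9 and only the trans-decalin can result; the one new stereocentre, C2, is set by protonation of the α-sulfonyl carbanion, should favour the equatorial sulfone, and disappears in step 7. The step needs hydrogen-atom transfer to the isopropenyl alkene in preference to the enone and the vinyl sulfone, which the preference of the metal hydride for electron-rich alkenes should secure, and the enone cannot trap the C4 radical because only a four-membered ring could form.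

Step 6
Reactants: 10 sulfonyl decalin enone
Product: 11 2α-(phenylsulfonyl)-9-(triisopropylsilyloxy)-11,12,13,14,15,16-hexanorlabda-6,8-diene
Conditions: i-Pr3SiOTf, Et3N, CH2Cl2, 0 °C → rt
Reagents that add atoms: triisopropylsilyl trifluoromethanesulfonate, CC(C)[Si](C(C)C)(C(C)C)OS(=O)(=O)C(F)(F)F
Why: Soft enolization (O-silylation, then γ-deprotonation at C6 by the amine, since the α'-carbon C10 is quaternary) gives the linear silyl dienol ether, which masks the easily reduced enone for step 7 and prepares the C6 oxygenation of step 8.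

Step 7
Reactants: 11 sulfonyl silyl dienol ether
Product: 12 9-(triisopropylsilyloxy)-11,12,13,14,15,16-hexanorlabda-6,8-diene
Conditions: Na(Hg) (6% Na), Na2HPO4, THF/MeOH, −20 → 0 °C
Reagents that add atoms: none
Why: Reductive desulfonylation by electron transfer from sodium amalgam in buffered methanol (the reduction of the classical Julia sequence) cleaves the C2–S bond, while the electron-rich silyloxydiene, unlike the free enone, is not reducible and the bulky silyl enol ether should survive the buffered medium.

Step 8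
Reactants: 12 silyl dienol ether
Product: 14 6α-hydroxy-11,12,13,14,15,16-hexanorlabd-7-en-9-one, via 6α,7α-epoxide 13 (not isolated)
Conditions: DMDO, acetone/CH2Cl2, −78 → −20 °C; then HF·pyridine, THF, 0 °C
Reagents that add atoms: dimethyldioxirane, CC1(C)OO1
Why: Vinylogous Rubottom oxidation, in which the dioxirane epoxidizes the terminal, less hindered C6=C7 bond of the silyloxydiene (γ-selectivity typical of neutral silyl dienol ethers, reinforced because C8=C9 is tetrasubstituted and flanked by C10 and the silyl group) from the α-face away from the axial C10 and C4 methyls, and loss of the silyl group opens the epoxide to the γ-hydroxy enone.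

Step 9
Reactants: 14 γ-hydroxy enone
Product: 15 6α-(trimethylsilyloxy)-11,12,13,14,15,16-hexanorlabd-7-en-9-one
Conditions: Me3SiCl, imidazole, CH2Cl2, 0 °C
Reagents that add atoms: chlorotrimethylsilane, C[Si](C)(C)Cl
Why: Silylation of the secondary allylic alcohol gives a base-stable but very easily removed ether, so the organometallic reagent of step 15 is not quenched.

Step 10
Reactants: 16 but-3-yn-1-ol
Product: 17 tert-butyl(but-3-yn-1-yloxy)dimethylsilane
Conditions: t-BuMe2SiCl, imidazole, CH2Cl2, rt
Reagents that add atoms: tert-butylchlorodimethylsilane, CC(C)(C)[Si](C)(C)Cl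
Why: Silyl protection of the primary alcohol lets it pass the organoaluminium and organolithium reagents of step 11.

Step 11
Reactants: 17 silyl-protected butynol
Product: 20 (2E)-5-(tert-butyldimethylsilyloxy)-3-methylpent-2-en-1-ol, via alkenyldimethylalane 18 (not isolated), via lithium alkenylalanate 19 (not isolated)
Conditions: Me3Al, Cp2ZrCl2 (0.25 equiv), CH2Cl2, 0 °C → rt; then n-BuLi, THF, −30 °C; then (CH2O)n, → rt
Reagents that add atoms: trimethylaluminium, C[Al](C)C; paraformaldehyde (as formaldehyde), C=O
Why: Zirconium-catalysed Negishi carboalumination adds methyl and aluminium syn across the terminal alkyne with methyl on the internal carbon, which fixes the E geometry of the future C13=C14 bond, and the derived alanate is hydroxymethylated by formaldehyde with retention of alkene geometry.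

Step 12
Reactants: 20 allylic alcohol
Product: 21 (2E)-1-(tert-butyldiphenylsilyloxy)-5-(tert-butyldimethylsilyloxy)-3-methylpent-2-ene
Conditions: t-BuPh2SiCl, imidazole, CH2Cl2, rt
Reagents that add atoms: tert-butylchlorodiphenylsilane, CC(C)(C)[Si](Cl)(c1ccccc1)c1ccccc1
Why: Silylation of the primary allylic alcohol installs the bulkier, more acid-stable silyl group that has to last until step 22.

Step 13
Reactants: 21 bis-silyl ether
Product: 22 (3E)-5-(tert-butyldiphenylsilyloxy)-3-methylpent-3-en-1-ol
Conditions: PPTS, MeOH, rt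
Reagents that add atoms: none
Why: Acid-catalysed methanolysis cleaves a primary tert-butyldimethylsilyl ether far faster than a tert-butyldiphenylsilyl ether (selective silyl ether solvolysis).

Step 14
Reactants: 22 homoallylic alcohol
Product: 23 (2E)-1-(tert-butyldiphenylsilyloxy)-5-iodo-3-methylpent-2-ene
Conditions: I2, PPh3, imidazole, CH2Cl2, 0 °C
Reagents that add atoms: iodine, II
Why: Appel-type iodination (oxyphosphonium activation, then SN2 displacement by iodide) of an unhindered primary alcohol.

Step 15
Reactants: 23 side-chain iodide; 15 silyloxy enone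
Product: 27 15-(tert-butyldiphenylsilyloxy)labda-7,13E-diene-6α,9β-diol (C11 on the α-face), via alkyllithium 24 (not isolated), via alkylcerium dichloride 25 (not isolated), via C6 trimethylsilyl ether 26 (not isolated)
Conditions: 23, t-BuLi (2.1 equiv), Et2O/pentane, −78 °C; CeCl3, THF, −78 °C; then 15, −78 → −40 °C; then K2CO3, MeOH, 0 °C
Reagents that add atoms: none
Why: Lithium–iodine exchange gives the primary alkyllithium, and transmetalation to the weakly basic, oxophilic organocerium reagent should secure clean 1,2-addition to the hindered C9 enone carbonyl, expected from the α-face opposite the C10 methyl, after which mild methanolysis removes the trimethylsilyl group.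

Step 16
Reactants: 27 diol
Product: 28 15-(tert-butyldiphenylsilyloxy)-9β-hydroxylabda-7,13E-dien-6-one
Conditions: Dess–Martin periodinane, NaHCO3, CH2Cl2, 0 °C → rt
Reagents that add atoms: none
Why: Dess–Martin oxidation converts the secondary allylic alcohol into the enone, while the tertiary C9 alcohol cannot be oxidized and the buffer protects it from acid-induced ionization.

Step 17
Reactants: 28 γ-hydroxy enone
Product: 30 15-(tert-butyldiphenylsilyloxy)labda-8,13E-dien-6-one, via samarium dienolate 29 (not isolated)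
Conditions: SmI2 (2.5 equiv), THF, −78 °C; then saturated aq NH4Cl, −78 °C → rt
Reagents that add atoms: none
Why: Two-electron reduction of the enone by SmI2 puts carbanion character on C8, which expels the adjacent C9 hydroxyl (reductive cleavage of a γ-oxygenated enone, the vinylogous form of α-heteroatom ketone reduction), and kinetic protonation of the resulting dienolate at its α-carbon C7 gives the β,γ-unsaturated ketone with the tetrasubstituted C8=C9 alkene.

Step 18
Reactants: 30 β,γ-unsaturated ketone
Product: 32 15-(tert-butyldiphenylsilyloxy)-7α-hydroxylabda-8,13E-dien-6-one, via potassium dienolate 31 (not isolated)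
Conditions: KN(SiMe3)2, THF, −78 °C; then 2-(phenylsulfonyl)-3-phenyloxaziridine, −78 °C; AcOH quench
Reagents that add atoms: 2-(phenylsulfonyl)-3-phenyloxaziridine, O=S(=O)(N1OC1c1ccccc1)c1ccccc1
Why: Deprotonation at the doubly activated C7 methylene (α to the ketone and allylic) gives the dienolate, which as a metal dienolate is oxidized at its α-carbon by the N-sulfonyloxaziridine (enolate hydroxylation), and oxygen is delivered to the α-face because the β-face of ring B is screened by the axial methyls on C10 and C4, which sets the 7α-hydroxyl.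

Step 19
Reactants: 32 α-hydroxy ketone
Product: 33 15-(tert-butyldiphenylsilyloxy)labda-8,13E-diene-6β,7α-diol
Conditions: NaBH4, MeOH/CH2Cl2, −40 → 0 °C
Reagents that add atoms: none
Why: Borohydride reduction of the C6 ketone should take place from the α-face only, because the β-face is syn-axial to the C10 and C4β methyls, which gives the axial 6β-alcohol and removes the base-sensitive ketol.

Step 20
Reactants: 33 6β,7α-diol
Product: 34 15-(tert-butyldiphenylsilyloxy)-6β-hydroxylabda-8,13E-dien-7α-yl 3-methylbutanoate
Conditions: isovaleryl chloride (1.2 equiv), pyridine, DMAP (catalytic), CH2Cl2, −20 → 0 °C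
Reagents that add atoms: 3-methylbutanoyl chloride, CC(C)CC(=O)Cl
Why: Nucleophile-catalysed acylation should discriminate the accessible allylic 7α-hydroxyl from the 6β-hydroxyl, which is 1,3-diaxial to two methyl groups, and acyl migration is not expected because the two oxygens are trans-diaxial.

Step 21
Reactants: 34 hydroxy isovalerate
Product: 35 6β-acetoxy-15-(tert-butyldiphenylsilyloxy)labda-8,13E-dien-7α-yl 3-methylbutanoate
Conditions: Ac2O, DMAP, Et3N, CH2Cl2, 40 °C
Reagents that add atoms: acetic anhydride, CC(=O)OC(C)=O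
Why: DMAP-catalysed acetylation under forcing conditions esterifies the one remaining, hindered axial alcohol, all other functionality being protected or inert.

Step 22
Reactants: 35 silyl ether diester
Product: 36 6β-acetoxy-15-hydroxylabda-8,13E-dien-7α-yl 3-methylbutanoate
Conditions: HF·pyridine, pyridine, THF, 0 °C → rt
Reagents that add atoms: none
Why: Buffered fluoride cleavage of the silyl ether leaves both esters, including the allylic C7 ester, untouched.

Step 23
Reactants: 36 allylic alcohol
Product: 38 6β-acetoxy-7α-(3-methylbutanoyloxy)labda-8,13E-dien-15-oic acid (CNP0328312.2), via 15-aldehyde 37 (not isolated)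
Conditions: TEMPO (catalytic), PhI(OAc)2, CH2Cl2, rt; then NaClO2, NaH2PO4, 2-methyl-2-butene, t-BuOH/H2O, rt
Reagents that add atoms: sodium chlorite, [Na+].[O-]Cl=O
Why: Oxoammonium oxidation of the primary allylic alcohol stops at the enal, and Pinnick oxidation with chlorite and a hypochlorite scavenger converts it into the acid without touching the ring alkene, the esters or the 13E geometry.

**Compound list**

1 | allyl phenyl sulfide | C=CCSc1ccccc1 | starting material
2 | 1,3-dibromo-2-(phenylthio)propane | BrCC(CBr)Sc1ccccc1 | intermediate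
3 | 3-bromo-2-(phenylthio)prop-1-ene | C=C(CBr)Sc1ccccc1 | intermediate
4 | 3-bromo-2-(phenylsulfonyl)prop-1-ene | C=C(CBr)S(=O)(=O)c1ccccc1 | intermediate
5 | (R)-carvone | CC1=CC[C@H](CC1=O)C(C)=C | starting material
6 | lithium cross-conjugated enolate of (R)-carvone | CC1=CC[C@@H](C(C)=C)C=C1O[Li] | intermediate
7 | (5R,6S)-2,6-dimethyl-5-(prop-1-en-2-yl)cyclohex-2-en-1-one | CC1=CC[C@@H](C(C)=C)[C@H](C)C1=O | intermediate
8 | lithium enolate of 6-methylcarvone | CC1=CC[C@@H](C(C)=C)C(C)=C1O[Li] | intermediate
9 | (5S,6S)-2,6-dimethyl-6-[2-(phenylsulfonyl)prop-2-en-1-yl]-5-(prop-1-en-2-yl)cyclohex-2-en-1-one | CC1=CC[C@@H](C(C)=C)[C@](C)(CC(=C)S(=O)(=O)c2ccccc2)C1=O | intermediate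
10 | 2α-(phenylsulfonyl)-11,12,13,14,15,16-hexanorlabd-7-en-9-one | CC1=CC[C@H]2C(C)(C)C[C@H](S(=O)(=O)c3ccccc3)C[C@]2(C)C1=O | intermediate
11 | 2α-(phenylsulfonyl)-9-(triisopropylsilyloxy)-11,12,13,14,15,16-hexanorlabda-6,8-diene | C1=CC(C)=C(O[Si](C(C)C)(C(C)C)C(C)C)[C@@]2(C)C[C@@H](S(=O)(=O)c3ccccc3)CC(C)(C)[C@H]12 | intermediate
12 | 9-(triisopropylsilyloxy)-11,12,13,14,15,16-hexanorlabda-6,8-diene | C1=CC(C)=C(O[Si](C(C)C)(C(C)C)C(C)C)[C@@]2(C)CCCC(C)(C)[C@H]12 | intermediate
13 | 6α,7α-epoxy-9-(triisopropylsilyloxy)-11,12,13,14,15,16-hexanorlabd-8-ene | O1[C@H]2[C@@H]1C(C)=C(O[Si](C(C)C)(C(C)C)C(C)C)[C@@]3(C)CCCC(C)(C)[C@H]23 | intermediate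
14 | 6α-hydroxy-11,12,13,14,15,16-hexanorlabd-7-en-9-one | O[C@H]1C=C(C)C(=O)[C@@]2(C)CCCC(C)(C)[C@H]12 | intermediate
15 | 6α-(trimethylsilyloxy)-11,12,13,14,15,16-hexanorlabd-7-en-9-one | C[Si](C)(C)O[C@H]1C=C(C)C(=O)[C@@]2(C)CCCC(C)(C)[C@H]12 | intermediate
16 | but-3-yn-1-ol | C#CCCO | starting material
17 | tert-butyl(but-3-yn-1-yloxy)dimethylsilane | C#CCCO[Si](C)(C)C(C)(C)C | intermediate
18 | [(1E)-4-(tert-butyldimethylsilyloxy)-2-methylbut-1-en-1-yl]dimethylalane | C[Al](C)/C=C(C)/CCO[Si](C)(C)C(C)(C)C | intermediate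
19 | lithium butyl[(1E)-4-(tert-butyldimethylsilyloxy)-2-methylbut-1-en-1-yl]dimethylalanate | [Li+].CCCC[Al-](C)(C)/C=C(C)/CCO[Si](C)(C)C(C)(C)C | intermediate
20 | (2E)-5-(tert-butyldimethylsilyloxy)-3-methylpent-2-en-1-ol | OC/C=C(C)/CCO[Si](C)(C)C(C)(C)C | intermediate
21 | (2E)-1-(tert-butyldiphenylsilyloxy)-5-(tert-butyldimethylsilyloxy)-3-methylpent-2-ene | CC(C)(C)[Si](C)(C)OCC/C(C)=C/CO[Si](c1ccccc1)(c1ccccc1)C(C)(C)C | intermediate
22 | (3E)-5-(tert-butyldiphenylsilyloxy)-3-methylpent-3-en-1-ol | OCC/C(C)=C/CO[Si](c1ccccc1)(c1ccccc1)C(C)(C)C | intermediate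
23 | (2E)-1-(tert-butyldiphenylsilyloxy)-5-iodo-3-methylpent-2-ene | ICC/C(C)=C/CO[Si](c1ccccc1)(c1ccccc1)C(C)(C)C | intermediate
24 | [(3E)-5-(tert-butyldiphenylsilyloxy)-3-methylpent-3-en-1-yl]lithium | [Li]CC/C(C)=C/CO[Si](c1ccccc1)(c1ccccc1)C(C)(C)C | intermediate
25 | [(3E)-5-(tert-butyldiphenylsilyloxy)-3-methylpent-3-en-1-yl]cerium dichloride | Cl[Ce](Cl)CC/C(C)=C/CO[Si](c1ccccc1)(c1ccccc1)C(C)(C)C | intermediate
26 | 15-(tert-butyldiphenylsilyloxy)-6α-(trimethylsilyloxy)labda-7,13E-dien-9β-ol | C[Si](C)(C)O[C@H]1C=C(C)[C@@](O)(CC/C(C)=C/CO[Si](c3ccccc3)(c3ccccc3)C(C)(C)C)[C@@]2(C)CCCC(C)(C)[C@H]12 | intermediate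
27 | 15-(tert-butyldiphenylsilyloxy)labda-7,13E-diene-6α,9β-diol | O[C@H]1C=C(C)[C@@](O)(CC/C(C)=C/CO[Si](c3ccccc3)(c3ccccc3)C(C)(C)C)[C@@]2(C)CCCC(C)(C)[C@H]12 | intermediate
28 | 15-(tert-butyldiphenylsilyloxy)-9β-hydroxylabda-7,13E-dien-6-one | O=C1C=C(C)[C@@](O)(CC/C(C)=C/CO[Si](c3ccccc3)(c3ccccc3)C(C)(C)C)[C@@]2(C)CCCC(C)(C)[C@H]12 | intermediate
29 | diiodosamarium 6,8-dienolate of 30 (trivalent samarium) | I[Sm](I)OC1=CC(C)=C(CC/C(C)=C/CO[Si](c3ccccc3)(c3ccccc3)C(C)(C)C)[C@@]2(C)CCCC(C)(C)[C@H]12 | intermediate
30 | 15-(tert-butyldiphenylsilyloxy)labda-8,13E-dien-6-one | O=C1CC(C)=C(CC/C(C)=C/CO[Si](c3ccccc3)(c3ccccc3)C(C)(C)C)[C@@]2(C)CCCC(C)(C)[C@H]12 | intermediate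
31 | potassium 6,8-dienolate of 30 | [K+].[O-]C1=CC(C)=C(CC/C(C)=C/CO[Si](c3ccccc3)(c3ccccc3)C(C)(C)C)[C@@]2(C)CCCC(C)(C)[C@H]12 | intermediate
32 | 15-(tert-butyldiphenylsilyloxy)-7α-hydroxylabda-8,13E-dien-6-one | O=C1[C@@H](O)C(C)=C(CC/C(C)=C/CO[Si](c3ccccc3)(c3ccccc3)C(C)(C)C)[C@@]2(C)CCCC(C)(C)[C@H]12 | intermediate
33 | 15-(tert-butyldiphenylsilyloxy)labda-8,13E-diene-6β,7α-diol | O[C@@H]1[C@@H](O)C(C)=C(CC/C(C)=C/CO[Si](c3ccccc3)(c3ccccc3)C(C)(C)C)[C@@]2(C)CCCC(C)(C)[C@H]12 | intermediate
34 | 15-(tert-butyldiphenylsilyloxy)-6β-hydroxylabda-8,13E-dien-7α-yl 3-methylbutanoate | O[C@@H]1[C@@H](OC(=O)CC(C)C)C(C)=C(CC/C(C)=C/CO[Si](c3ccccc3)(c3ccccc3)C(C)(C)C)[C@@]2(C)CCCC(C)(C)[C@H]12 | intermediate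
35 | 6β-acetoxy-15-(tert-butyldiphenylsilyloxy)labda-8,13E-dien-7α-yl 3-methylbutanoate | CC(=O)O[C@@H]1[C@@H](OC(=O)CC(C)C)C(C)=C(CC/C(C)=C/CO[Si](c3ccccc3)(c3ccccc3)C(C)(C)C)[C@@]2(C)CCCC(C)(C)[C@H]12 | intermediate
36 | 6β-acetoxy-15-hydroxylabda-8,13E-dien-7α-yl 3-methylbutanoate | CC(=O)O[C@@H]1[C@@H](OC(=O)CC(C)C)C(C)=C(CC/C(C)=C/CO)[C@@]2(C)CCCC(C)(C)[C@H]12 | intermediate
37 | 6β-acetoxy-15-oxolabda-8,13E-dien-7α-yl 3-methylbutanoate | CC(=O)O[C@@H]1[C@@H](OC(=O)CC(C)C)C(C)=C(CC/C(C)=C/C=O)[C@@]2(C)CCCC(C)(C)[C@H]12 | intermediate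
38 | 6β-acetoxy-7α-(3-methylbutanoyloxy)labda-8,13E-dien-15-oic acid | CC(=O)O[C@@H]1[C@@H](OC(=O)CC(C)C)C(C)=C(CC/C(C)=C/C(=O)O)[C@@]2(C)CCCC(C)(C)[C@H]12 | target

**Step count and risks**

Total step count: 23. Longest linear sequence: 17 steps (steps 1, 2, 4–9 and 15–23, from allyl phenyl sulfide; 16 steps counted from (R)-carvone).

Steps most likely to fail:

1. Step 17. Expulsion of the unactivated tertiary C9 hydroxyl may be slower than protonation or dimerization of the reduced enone, and the dienolate may be protonated at C9 instead of C7. The fallback sets out from 15 and returns at 30. Conjugate reduction of 15 with LiBH(s-Bu)3 and trapping of the C9 enolate with PhNTf2 would give the enol triflate F1. The alkyllithium 24, generated from 23 as in step 15, would be transmetalated with ZnCl2 to the alkylzinc chloride F2. Negishi coupling of F1 and F2 with Pd(dppf)Cl2 as catalyst would form C9–C11 directly on the C8=C9 alkene and give the silyl ether F3. K2CO3 in methanol would free the 6α-alcohol F4, and buffered Dess–Martin oxidation would give 30, so no leaving group at C9 is needed.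

2. Step 18. The oxidant may fail to discriminate the faces of the dienolate, and the product ketol may isomerize under the basic conditions by migration of the C8=C9 bond into conjugation. The fallback sets out from 30 and returns at 34. It makes the C7–O bond by epoxide opening instead of electrophilic oxygenation:
- Bromination of the potassium dienolate with N-bromosuccinimide at −78 °C would give the 7α-bromo ketone F5.
- NaBH4 would reduce it from the α-face to the trans-diaxial bromohydrin F6.
- K2CO3 in methanol would close the 6β,7β-epoxide F7 with inversion at C7.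
- Caesium isovalerate (isovaleric acid, Cs2CO3, DMF) would open the vinyl epoxide at the allylic carbon C7 from the α-face (trans-diaxial opening) to give 34, with the 7α-isovalerate and the free 6β-hydroxyl.

3. Step 5. Hydrogen-atom transfer may also reach the vinyl sulfone, or the C4 radical may be reduced before it cyclizes (net hydrogenation of the isopropenyl group). The fallback sets out from 9 and returns at 10. Markovnikov addition of HBr (HBr in AcOH, 0 °C) to the isopropenyl group would give the tertiary bromide F8. Slow addition of Bu3SnH with AIBN in benzene at 80 °C would generate the same C4 radical from the C–Br bond for the same 6-endo Giese closure onto the vinyl sulfone, giving 10.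

**Further compounds**

F1 | step 17 | 6α-(trimethylsilyloxy)-11,12,13,14,15,16-hexanorlabd-8-en-9-yl trifluoromethanesulfonate | C[Si](C)(C)O[C@H]1CC(C)=C(OS(=O)(=O)C(F)(F)F)[C@@]2(C)CCCC(C)(C)[C@H]12
F2 | step 17 | [(3E)-5-(tert-butyldiphenylsilyloxy)-3-methylpent-3-en-1-yl]zinc chloride | Cl[Zn]CC/C(C)=C/CO[Si](c1ccccc1)(c1ccccc1)C(C)(C)C
F3 | step 17 | 15-(tert-butyldiphenylsilyloxy)-6α-(trimethylsilyloxy)labda-8,13E-diene | C[Si](C)(C)O[C@H]1CC(C)=C(CC/C(C)=C/CO[Si](c3ccccc3)(c3ccccc3)C(C)(C)C)[C@@]2(C)CCCC(C)(C)[C@H]12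
F4 | step 17 | 15-(tert-butyldiphenylsilyloxy)labda-8,13E-dien-6α-ol | O[C@H]1CC(C)=C(CC/C(C)=C/CO[Si](c3ccccc3)(c3ccccc3)C(C)(C)C)[C@@]2(C)CCCC(C)(C)[C@H]12
F5 | step 18 | 7α-bromo-15-(tert-butyldiphenylsilyloxy)labda-8,13E-dien-6-one | O=C1[C@@H](Br)C(C)=C(CC/C(C)=C/CO[Si](c3ccccc3)(c3ccccc3)C(C)(C)C)[C@@]2(C)CCCC(C)(C)[C@H]12
F6 | step 18 | 7α-bromo-15-(tert-butyldiphenylsilyloxy)labda-8,13E-dien-6β-ol | O[C@@H]1[C@@H](Br)C(C)=C(CC/C(C)=C/CO[Si](c3ccccc3)(c3ccccc3)C(C)(C)C)[C@@]2(C)CCCC(C)(C)[C@H]12
F7 | step 18 | 15-(tert-butyldiphenylsilyloxy)-6β,7β-epoxylabda-8,13E-diene | O1[C@@H]2[C@H]1C(C)=C(CC/C(C)=C/CO[Si](c4ccccc4)(c4ccccc4)C(C)(C)C)[C@@]3(C)CCCC(C)(C)[C@H]23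
F8 | step 5 | (5R,6S)-5-(2-bromopropan-2-yl)-2,6-dimethyl-6-[2-(phenylsulfonyl)prop-2-en-1-yl]cyclohex-2-en-1-one | CC1=CC[C@@H](C(C)(C)Br)[C@](C)(CC(=C)S(=O)(=O)c2ccccc2)C1=O
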